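**Plan**

- The target is a 35-membered lactone made of the ring oxygen, the carbonyl carbon C1 and 33 consecutive unsubstituted methylenes C2–C34 (chain numbering from the carbonyl; C34 carries the ring oxygen). Because this run has no branch, heteroatom or stereocentre, any C–C bond of the ring can serve as the closure site.
- Retrosynthetic cuts, in order: C25–C26 (drawn back to a C25=C26 alkene and opened by ring-closing olefin metathesis to a diene ester); then the ester C1(=O)–O bond (hexacos-25-enoic acid and dec-9-en-1-ol); then C15–C16 of the acid (15-bromopentadecanoic acid and the Grignard reagent of 11-bromoundec-1-ene).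
- Forward: C15–C16 is joined first by copper-catalysed alkyl–alkyl coupling, the ester is formed second, the only ring is closed third by metathesis at C25=C26, and hydrogenation finishes the synthesis.
- C25–C26 is chosen because it divides the chain into a C26 acid and a C10 alcohol reachable from purchasable pieces, and keeps both reacting alkenes 23 and 8 methylenes away from the ester.
- Stereochemistry: the target has none; the only stereo-element that ever appears, the C25=C26 geometry, is erased in the last step.

Key step: step 3

Remark: chain locants C1–C34 correspond to C2–C35 in the ring names, so the C25=C26 alkene is the 26-ene of compound 9.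
Assumption: step 3 is expected to give both alkene isomers; compound 9 is drawn and listed as the E isomer, and the mixture is carried into step 4, where both converge.

**Step 1**
Reactants: 1 11-bromoundec-1-ene; 2 15-bromopentadecanoic acid
Product: 6 hexacos-25-enoic acid, via undec-10-en-1-ylmagnesium bromide 3 (not isolated), via chloromagnesium 15-bromopentadecanoate 4 (not isolated), via chloromagnesium hexacos-25-enoate 5 (not isolated)
Conditions: (a) 1 (1.4 equiv), Mg turnings, THF, rt to 45 °C; (b) 2, MeMgCl (1.0 equiv), THF, −20 °C; (c) solution of 3 added to 4, Li2CuCl4 (3 mol %), THF, −20 °C to rt; 1 M HCl work-up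
Reagents that add atoms: none
Why: Copper-catalysed Grignard alkyl–alkyl cross-coupling (Kochi coupling) of a primary alkylmagnesium bromide with a primary alkyl bromide should join C15 to C16, the acid being masked in the flask as its chloromagnesium carboxylate, which does not add Grignard reagents at this temperature, while the terminal alkene is a spectator.

**Step 2**
Reactants: 6 hexacos-25-enoic acid; 7 dec-9-en-1-ol
Product: 8 dec-9-en-1-yl hexacos-25-enoate
Conditions: DCC (1.2 equiv), DMAP (0.1 equiv), CH2Cl2, rt to 35 °C
Reagents that add atoms: none
Why: Steglich esterification, in which DCC turns the acid into an O-acylisourea and DMAP relays the acyl group to the unhindered primary alcohol, should give the ester without touching either terminal alkene.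

**Step 3**
Reactants: 8 dec-9-en-1-yl hexacos-25-enoate
Product: 9 (E)-oxacyclopentatriacont-26-en-2-one
Conditions: RuCl2(H2IMes)(PCy3)(=CHPh) (second-generation Grubbs catalyst, 5 mol %), 1,4-benzoquinone (10 mol %), CH2Cl2, 40 °C, 8 added over 8 h to a final 0.5 mM, Ar sparge; then ethyl vinyl ether
Reagents that add atoms: none
Why: Loss of PCy3 from the precatalyst gives a 14-electron ruthenium benzylidene that exchanges onto one terminal alkene of 8, and the resulting alkylidene adds [2+2] to the second terminal alkene to give a ruthenacyclobutane whose cycloreversion releases 9 and a ruthenium methylidene that re-enters the cycle with expulsion of ethylene (Chauvin mechanism). The closest known reaction type is ruthenium-catalysed ring-closing olefin metathesis of α,ω-diene esters to large-ring musk-type lactones. The single 35-membered ring closes end to end by forming the endocyclic C25=C26 double bond, which lies 23 methylenes from the carbonyl and 8 methylenes from the ring oxygen, so neither carbonyl chelation nor steric hindrance affects these two unhindered monosubstituted olefins. No stereocentre is created, and the alkene geometry (E expected to predominate under the reversible conditions) is immaterial because step 4 removes it. The selectivity needed is ring closure over acyclic diene metathesis oligomerisation, secured by sub-millimolar pseudo-dilution, continuous removal of ethylene and the strain-free, unsubstituted polymethylene ring, whose oligomers can backbite to the monomeric ring under this reversible catalyst. Double-bond migration, which would trim methylenes from the ring, is held back by 1,4-benzoquinone as a scavenger of ruthenium hydrides.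

**Step 4**
Reactants: 9 (E)-oxacyclopentatriacont-26-en-2-one
Product: 10 oxacyclopentatriacontan-2-one
Conditions: H2 (1 atm), 10% Pd/C (palladium on carbon), EtOAc, rt
Reagents that add atoms: none
Why: Heterogeneous catalytic hydrogenation of an unhindered 1,2-disubstituted alkene over Pd/C should saturate both alkene isomers to the same lactone, the ester being inert to hydrogen at atmospheric pressure.

**Compound list**

1 | 11-bromoundec-1-ene | C=CCCCCCCCCCBr | starting material
2 | 15-bromopentadecanoic acid | OC(=O)CCCCCCCCCCCCCCBr | starting material
3 | undec-10-en-1-ylmagnesium bromide | C=CCCCCCCCCC[Mg]Br | intermediate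
4 | chloromagnesium 15-bromopentadecanoate | BrCCCCCCCCCCCCCCC(=O)O[Mg]Cl | intermediate
5 | chloromagnesium hexacos-25-enoate | C=CCCCCCCCCCCCCCCCCCCCCCCCC(=O)O[Mg]Cl | intermediate
6 | hexacos-25-enoic acid | C=CCCCCCCCCCCCCCCCCCCCCCCCC(=O)O | intermediate
7 | dec-9-en-1-ol | OCCCCCCCCC=C | starting material
8 | dec-9-en-1-yl hexacos-25-enoate | C=CCCCCCCCCCCCCCCCCCCCCCCCC(=O)OCCCCCCCCC=C | intermediate
9 | (E)-oxacyclopentatriacont-26-en-2-one (E drawn; Z isomer expected alongside) | O=C1CCCCCCCCCCCCCCCCCCCCCCC/C=C/CCCCCCCCO1 | intermediate
10 | oxacyclopentatriacontan-2-one | O=C1CCCCCCCCCCCCCCCCCCCCCCCCCCCCCCCCCO1 | target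

Total step count: 4
Longest linear sequence: 4 steps (1 and 2 to 6, then 8, 9 and 10)

**Steps most likely to fail**

Step 3. Intermolecular metathesis may outrun ring closure and give oligomers, or double-bond migration may precede closure and contract the ring. The fallback makes the C25=C26 bond intermolecularly and closes the ring at the lactone C–O bond instead. It sets out from acid 6: cross-metathesis with an excess of dec-9-en-1-ol 7 (4 equiv; RuCl2(H2IMes)(PCy3)(=CHPh), CH2Cl2, 40 °C) should give (E)-34-hydroxytetratriacont-25-enoic acid F1, either alkene geometry being acceptable. Hydrogenation (H2, Pd/C, THF/EtOAc) should then give 34-hydroxytetratriacontanoic acid F2. Yamaguchi macrolactonisation (2,4,6-trichlorobenzoyl chloride, Et3N, THF; then slow addition to DMAP in toluene at reflux, about 1 mM) should pass through 34-hydroxytetratriacontanoic 2,4,6-trichlorobenzoic anhydride F3 and come back to the route at target 10.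

Step 1. Homocoupling of the Grignard reagent and stalling through precipitation of the magnesium carboxylate at low temperature may erode the coupling. The fallback installs the ester first and uses ester-tolerant organozinc chemistry. It sets out from bromo acid 2: Steglich esterification with 7 (DCC, DMAP, CH2Cl2) should give dec-9-en-1-yl 15-bromopentadecanoate F4. Zinc insertion into 1 (Zn dust, catalytic I2, DMA, 80 °C) should give undec-10-en-1-ylzinc bromide F5. Palladium-catalysed alkyl–alkyl Negishi coupling of F5 with F4 (Pd2(dba)3, tricyclopentylphosphine, N-methylimidazole, THF/NMP, 80 °C) should come back to the route at diene ester 8, bypassing 6.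

Step 2. Rearrangement of the O-acylisourea to the unreactive N-acylurea may compete while the sparingly soluble C26 acid dissolves slowly. The fallback forms the ester by O-alkylation instead of acyl activation. It sets out from 6: deprotonation with Cs2CO3 (DMF/THF, 60 °C) should give caesium hexacos-25-enoate F6, and its SN2 alkylation with purchased 10-bromodec-1-ene (C=CCCCCCCCCBr) should come back to the route at 8.

**Further compounds**

F1 | step 3 | (E)-34-hydroxytetratriacont-25-enoic acid | OCCCCCCCC/C=C/CCCCCCCCCCCCCCCCCCCCCCCC(=O)O
F2 | step 3 | 34-hydroxytetratriacontanoic acid | OCCCCCCCCCCCCCCCCCCCCCCCCCCCCCCCCCC(=O)O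
F3 | step 3 | 34-hydroxytetratriacontanoic 2,4,6-trichlorobenzoic anhydride | OCCCCCCCCCCCCCCCCCCCCCCCCCCCCCCCCCC(=O)OC(=O)c1c(Cl)cc(Cl)cc1Cl
F4 | step 1 | dec-9-en-1-yl 15-bromopentadecanoate | BrCCCCCCCCCCCCCCC(=O)OCCCCCCCCC=C
F5 | step 1 | undec-10-en-1-ylzinc bromide | C=CCCCCCCCCC[Zn]Br
F6 | step 2 | caesium hexacos-25-enoate | C=CCCCCCCCCCCCCCCCCCCCCCCCC(=O)[O-].[Cs+]
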